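The numbers in the tables are calculated for substances that don't exist; the scatter is artificial.

I left Sunday's flask stirring at 20 °C. Whoever took over needed to know what it would hold at 3.0 h.

| setting | noon | winter | midnight | summer | Sunday's | Monday's | Thursday's | Tuesday's | Friday's | Wednesday's |
|---|---|---|---|---|---|---|---|---|---|---|
| starting material | 20 mM | 20 mM | 20 mM | 20 mM | 80 mM | 30 mM | 5.0 mM | 20 mM | 10 mM | 30 mM |
| coupling partner | 4.3 equiv | 4 equiv | 5.2 equiv | 5 equiv | 5.00 equiv | 5.00 equiv | 3.40 equiv | 5.00 equiv | 5.00 equiv | 5.00 equiv |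
| initiator | 2 mol% | 2 mol% | 2 mol% | 4.7 mol% | 6 mol% | 2 mol% | 2 mol% | 2 mol% | 2 mol% | 2 mol% |
| temperature | −15 °C | 25 °C | −15 °C | 25 °C | 20 °C | −10 °C | 5 °C | 20 °C | 60 °C | 20 °C |
| remark | run made earlier | run made earlier | run made earlier | run made earlier |  |  |  |  |  |  |
| time |  |  |  |  | 3.0 h | 3.0 h | 3.0 h | 3.0 h | 3.0 h | 3.0 h |

| run | time / h | product / % | starting material / % |
|---|---|---|---|
| noon | 5.00 | 3.5 | 96.5 |
| noon | 8.00 | 5.9 | 94.0 |
| noon | 15.0 | 12.1 | 89.6 |
| winter | 0.833 | 49.6 | 51.5 |
| winter | 1.50 | 57.0 | 41.4 |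
| winter | 2.50 | 62.3 | 38.4 |
| winter | 3.00 | 63.8 | 36.8 |
| midnight | 1.33 | 1.0 | 101.5 |
| midnight | 3.00 | 4.1 | 97.4 |
| midnight | 8.00 | 4.4 | 93.8 |
| midnight | 15.0 | 10.5 | 90.8 |
| summer | 0.250 | 37.5 | 62.0 |
| summer | 0.500 | 53.6 | 43.1 |
| summer | 1.33 | 75.0 | 24.2 |
| summer | 3.00 | 80.4 | 19.3 |

(scatter of a reading: 1 percentage point)

- the analysis behind the earlier runs scatters by 1 percentage point, standard deviation

- the flasks put in order of amount of product, in percent of the starting material charged, best first, at 3.0 h (Sunday's / Monday's / Thursday's / Tuesday's / Friday's / Wednesday's)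
- the amount of product, in percent of the starting material charged of the flask you put first, at 3.0 h
- the amount of product, in percent of the starting material charged of the flask you put last, at 3.0 h

Winter and summer rose and then stalled. Winter left 36.8 % of its starting material at 3.00 h, so its reach was 1.00. By reach I meant minus the natural logarithm of the fraction of starting material left once a flask has stalled. Summer's reach was 1.65, a ratio of 1.65 to winter's, while the root of the loading ratio was 1.53. So I let reach grow as the root of c(initiator). Winter and summer both stood at 20 mM, so using concentration instead of loading was my assumption. I also carried the reach from 25 °C to 20 °C unchanged.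

c(initiator), Sunday's = 4.80 mM; winter = 0.400 mM

reach, Sunday's = 1.00 × √(4.80 mM / 0.400 mM) = 3.46

starting material left = 3.13 %; product = 96.9 %

Winter's product and starting material summed to 101 %, which is why I counted what was lost as product.

I did not want the bath cooled: midnight at −15 °C still showed 97.4 % of its starting material at 3.00 h, more than winter's 36.8 % at 3.00 h. I saw no case for adding coupling partner: at 15.0 h, 4.3 equiv gave 12.1 % and 5.2 equiv gave 10.5 %.

The forecast gave Sunday's > Wednesday's > Tuesday's > Friday's > Thursday's > Monday's, with 93 % first and 6 % last. Its ground was a plateau “which suggests rate ∝ √initiator, as in a radical chain”. My 96.9 % for Sunday's stood above its 93 %.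

Sunday's gave 98.3 %, Monday's gave 5.43 %, and the order was Sunday's > Wednesday's > Tuesday's > Friday's > Thursday's > Monday's.

    2 second chain carrier → ended chains B (k = 3.00 × 10⁷ M⁻¹ s⁻¹, Ea = 12.0 kJ mol⁻¹)
    coupling partner + first chain carrier → product + second chain carrier (k = 12900 M⁻¹ s⁻¹, Ea = 35.0 kJ mol⁻¹)
    initiator → 2 initiating radical (k = 0.0211 min⁻¹, Ea = 98.0 kJ mol⁻¹)
    starting material + second chain carrier → by-product + first chain carrier (k = 1.68 × 10⁵ M⁻¹ min⁻¹, Ea = 39.0 kJ mol⁻¹)
    starting material + initiating radical → capped initiator + first chain carrier (k = 46300 M⁻¹ s⁻¹, Ea = 12.0 kJ mol⁻¹)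
    2 first chain carrier → ended chains A (k = 1.00 × 10⁷ M⁻¹ s⁻¹, Ea = 11.0 kJ mol⁻¹)
    (constants at 20 °C)

At 3.00 h, Sunday's held 1.72 % of its starting material and 2.24 % of its initiator; minus the natural logarithm of that starting material fraction was 4.06, against my reach of 3.46. Wednesday's had the same c(initiator) rule applied to it:

reach, Wednesday's = 1.00 × √(0.600 mM / 0.400 mM) = 1.22

product = 70.5 %

Wednesday's flask gave 69.9 %.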